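**Strategy.** α‑Zeacarotene, (6R)‑7',8'‑dihydro‑ε,ψ‑carotene, is cut at C11=C12 and C11'=C12' into a C15 ε‑end phosphonium salt, the C10 trienedial and a farnesyl ylide. Its only stereocentre is C6 of the cyclohexene ring: the CH between quaternary C1 and the C4=C5 alkene, bearing chain carbon C7. It is made by a Wittig–Still [2,3]‑shift. An oxygen at C4 hands a CH2 group to C6 on its own face while the ring alkene moves from C5=C6 to C4=C5, so the carbinol configuration becomes the C6 configuration in one operation. The precursor is the tributylstannylmethyl ether of (S)‑2,4,4‑trimethylcyclohex‑2‑en‑1‑ol.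

Key step: step 4

Remark: carotenoid numbering is used for the target (ring C1–C6, chain from C7, primed numbers for the acyclic half). Disubstituted polyene alkenes formed by Wittig reactions are expected as E/Z mixtures and are equilibrated to E within the same step. Tributyl(iodomethyl)stannane and the other named reagents are taken as purchased.

**Step 1**
Reactants: 1 isobutyraldehyde; 2 pent‑1‑en‑3‑one
Product: 5 2,4,4‑trimethylcyclohex‑2‑en‑1‑one, via enamine 3 (not isolated), via keto aldehyde 4 (not isolated)
Conditions: pyrrolidine, toluene, reflux (Dean–Stark), concentrate; then 2, 0 °C → rt; then 8 M aq HCl, rt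
Reagents that add atoms: none
Why: Stork enamine Michael addition of 3 to the enone, hydrolysis to keto aldehyde 4 and intramolecular aldol condensation (Robinson‑type annulation) should give one cyclohexenone, because the aldehyde has no α‑hydrogen and only the ethyl ketone CH2 can close a six‑membered ring.

**Step 2**
Reactants: 5 2,4,4‑trimethylcyclohex‑2‑en‑1‑one
Product: 6 (S)‑2,4,4‑trimethylcyclohex‑2‑en‑1‑ol
Conditions: (R)‑2‑methyl‑CBS‑oxazaborolidine [(3aR)‑1‑methyl‑3,3‑diphenyltetrahydro‑1H,3H‑pyrrolo[1,2‑c][1,3,2]oxazaborole] (10 mol %), BH3·SMe2, THF, −20 °C; MeOH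
Reagents that add atoms: none
Why: Corey–Bakshi–Shibata reduction, in which the oxazaborolidine–borane complex binds the carbonyl with the larger C(CH3)=CH flank away from the catalyst and delivers hydride to one face, so the (R)‑catalyst should give the (S)‑carbinol that is the source of all later chirality.

**Step 3**
Reactants: 6 (S)‑2,4,4‑trimethylcyclohex‑2‑en‑1‑ol
Product: 8 tributyl({[(1S)‑2,4,4‑trimethylcyclohex‑2‑en‑1‑yl]oxy}methyl)stannane, via potassium alkoxide 7 (not isolated)
Conditions: KH, THF, 0 °C; Bu3SnCH2I, 0 °C → rt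
Reagents that add atoms: tributyl(iodomethyl)stannane, CCCC[Sn](CCCC)(CCCC)CI
Why: Williamson etherification in which alkoxide 7 displaces iodide from the unhindered primary iodomethyl carbon (SN2), leaving the carbinol stereocentre untouched.

**Step 4**
Reactants: 8 tributyl({[(1S)‑2,4,4‑trimethylcyclohex‑2‑en‑1‑yl]oxy}methyl)stannane
Product: 11 (R)‑α‑cyclogeraniol [(1R)‑2,6,6‑trimethylcyclohex‑2‑en‑1‑yl]methanol, via alkoxymethyllithium 9 (not isolated), via lithium alkoxide 10 (not isolated)
Conditions: n‑BuLi, THF, −78 °C → −40 °C; aq NH4Cl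
Reagents that add atoms: none
Why: Tin–lithium exchange at −78 °C gives the unstabilised α‑alkoxymethyllithium 9, which should rearrange by a concerted suprafacial [2,3]‑sigmatropic shift (Wittig–Still rearrangement of a stannylmethyl allyl ether) through a five‑membered envelope transition state: the CH2 carbanion bonds to the alkene carbon next to the gem‑dimethyl carbon, the π bond moves one position toward the former carbinol carbon and the C–O bond breaks, leaving lithium alkoxide 10. No ring is closed; the five‑membered array exists only in the transition state, and one C–C bond (C6–C7 of the target) is formed. The new stereocentre is controlled by the carbinol carbon, because the OCH2Li tether is too short to reach the opposite ring face, so the CH2 group arrives on the face that carried oxygen and (S)‑8 must give (R)‑11. The step needs complete 1,3‑chirality transfer and [2,3] over [1,2] selectivity; the first follows from the cyclic ether geometry (pseudoaxial C–O bond aligned with the π system in the half‑chair, the axial methyl of the gem‑dimethyl group on the other face), the second from the low temperature, since the radical‑pair 1,2‑shift needs more thermal activation. The migrating group is an unsubstituted CH2, so congestion next to the quaternary carbon should be tolerated, and the product is an alkoxide that can neither epimerise nor let the alkene slip into the tetrasubstituted position.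

**Step 5**
Reactants: 11 (R)‑α‑cyclogeraniol
Product: 12 (R)‑α‑cyclocitral (1R)‑2,6,6‑trimethylcyclohex‑2‑ene‑1‑carbaldehyde
Conditions: Dess–Martin periodinane, NaHCO3, CH2Cl2, 0 °C → rt
Reagents that add atoms: none
Why: Dess–Martin oxidation of a primary alcohol under buffered conditions, chosen so that the α‑stereocentre of the β,γ‑unsaturated aldehyde is not enolised and the alkene is not drawn into conjugation; the crude aldehyde is used at once.

**Step 6**
Reactants: 12 (R)‑α‑cyclocitral
Product: 13 (R)‑α‑ionone (3E)‑4‑[(1R)‑2,6,6‑trimethylcyclohex‑2‑en‑1‑yl]but‑3‑en‑2‑one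
Conditions: (EtO)2P(O)CH2C(O)CH3, Ba(OH)2 (activated), THF/H2O (40:1), rt
Reagents that add atoms: diethyl (2‑oxopropyl)phosphonate, CCOP(=O)(CC(C)=O)OCC
Why: Horner–Wadsworth–Emmons olefination with a β‑ketophosphonate under the mild Ba(OH)2 protocol should give the E‑enone, the weakly basic phosphonate anion adding to the aldehyde faster than the hindered C6–H is removed, so the stereocentre is carried through.

**Step 7**
Reactants: 13 (R)‑α‑ionone
Product: 14 vinyl‑α‑ionol (1E)‑3‑methyl‑1‑[(1R)‑2,6,6‑trimethylcyclohex‑2‑en‑1‑yl]penta‑1,4‑dien‑3‑ol (both carbinol epimers)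
Conditions: CH2=CHMgBr, THF, −20 °C → 0 °C; aq NH4Cl
Reagents that add atoms: vinylmagnesium bromide, C=C[Mg]Br
Why: 1,2‑Grignard addition to the enone carbonyl (standard vinyl‑ionol preparation); the new carbinol centre forms as both epimers, which is irrelevant because it is destroyed in step 8, and C6 is no longer activated by a carbonyl group.

**Step 8**
Reactants: 14 vinyl‑α‑ionol
Product: 15 {(2E,4E)‑3‑methyl‑5‑[(1R)‑2,6,6‑trimethylcyclohex‑2‑en‑1‑yl]penta‑2,4‑dien‑1‑yl}triphenylphosphonium bromide
Conditions: PPh3·HBr, MeOH, rt; crystallise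
Reagents that add atoms: triphenylphosphine hydrobromide, [Br-].c1ccc(cc1)[PH+](c1ccccc1)c1ccccc1
Why: Acid‑mediated allylic transposition (SN1'‑type phosphonium salt formation used for C15 Wittig salts): ionisation of the tertiary bis‑allylic alcohol gives a pentadienyl cation that PPh3 captures at the terminal CH2, and the conjugated E,E‑dienyl salt is expected as the thermodynamic, crystallisable product.

**Step 9**
Reactants: 16 (2E,6E)‑farnesol
Product: 17 (2E,6E)‑farnesyl bromide (2E,6E)‑1‑bromo‑3,7,11‑trimethyldodeca‑2,6,10‑triene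
Conditions: PBr3, Et2O, 0 °C
Reagents that add atoms: phosphorus tribromide, BrP(Br)Br
Why: SN2 conversion of a primary allylic alcohol into the bromide at low temperature, which should keep the 2E geometry and avoid allylic rearrangement.

**Step 10**
Reactants: 17 (2E,6E)‑farnesyl bromide
Product: 18 [(2E,6E)‑3,7,11‑trimethyldodeca‑2,6,10‑trien‑1‑yl]triphenylphosphonium bromide
Conditions: PPh3, toluene, rt, dark
Reagents that add atoms: triphenylphosphine, c1ccc(cc1)P(c1ccccc1)c1ccccc1
Why: Quaternisation of PPh3 by the primary allylic bromide (SN2), the standard preparation of an allylic Wittig salt, with all alkene geometries retained.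

**Step 11**
Reactants: 18 farnesyltriphenylphosphonium bromide; 19 (2E,4E,6E)‑2,7‑dimethylocta‑2,4,6‑trienedial
Product: 21 (2E,4E,6E,8E,10E,14E)‑2,7,11,15,19‑pentamethylicosa‑2,4,6,8,10,14,18‑heptaenal, via farnesylidene ylide 20 (not isolated)
Conditions: n‑BuLi, THF, −78 °C; added slowly to 19 (3 equiv), THF, −78 °C → rt; then I2 (cat.), CH2Cl2, rt, light
Reagents that add atoms: none
Why: Wittig olefination in which the ylide meets an excess of the symmetrical dialdehyde so that only one formyl group should react, and iodine‑catalysed equilibration converts the hindered Z isomer of the new disubstituted alkene (which would clash with the neighbouring methyl‑bearing carbon) into the E isomer.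

**Step 12**
Reactants: 15 C15 ε‑end phosphonium bromide; 21 C25 heptaenal
Product: 23 α‑zeacarotene [(6R)‑7',8'‑dihydro‑ε,ψ‑carotene], via C15 ylide 22 (not isolated)
Conditions: NaOMe, MeOH/CH2Cl2, 0 °C → rt; then heptane, reflux, N2; crystallise
Reagents that add atoms: none
Why: Wittig olefination of the polyenal with the conjugated C15 ylide under the NaOMe conditions usual for carotenoids forms C11=C12, heating in heptane should convert the sterically hindered 11Z isomer into the all‑E polyene, and the mild base leaves the doubly allylic C6–H alone.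

**Compound list**
1 | isobutyraldehyde (2‑methylpropanal) | CC(C)C=O | starting material
2 | pent‑1‑en‑3‑one (ethyl vinyl ketone) | CCC(=O)C=C | starting material
3 | 1‑(2‑methylprop‑1‑en‑1‑yl)pyrrolidine (enamine) | CC(C)=CN1CCCC1 | intermediate
4 | 2,2‑dimethyl‑5‑oxoheptanal (keto aldehyde) | CCC(=O)CCC(C)(C)C=O | intermediate
5 | 2,4,4‑trimethylcyclohex‑2‑en‑1‑one | CC1=CC(C)(C)CCC1=O | intermediate
6 | (S)‑2,4,4‑trimethylcyclohex‑2‑en‑1‑ol | O[C@@H]1C(C)=CC(C)(C)CC1 | intermediate
7 | potassium (1S)‑2,4,4‑trimethylcyclohex‑2‑en‑1‑olate | [K+].[O-][C@@H]1C(C)=CC(C)(C)CC1 | intermediate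
8 | tributyl({[(1S)‑2,4,4‑trimethylcyclohex‑2‑en‑1‑yl]oxy}methyl)stannane | CCCC[Sn](CCCC)(CCCC)CO[C@@H]1C(C)=CC(C)(C)CC1 | intermediate
9 | ({[(1S)‑2,4,4‑trimethylcyclohex‑2‑en‑1‑yl]oxy}methyl)lithium | [Li]CO[C@@H]1C(C)=CC(C)(C)CC1 | intermediate
10 | lithium [(1R)‑2,6,6‑trimethylcyclohex‑2‑en‑1‑yl]methanolate | [Li+].[O-]C[C@H]1C(C)=CCCC1(C)C | intermediate
11 | (R)‑α‑cyclogeraniol, [(1R)‑2,6,6‑trimethylcyclohex‑2‑en‑1‑yl]methanol | OC[C@H]1C(C)=CCCC1(C)C | intermediate
12 | (R)‑α‑cyclocitral, (1R)‑2,6,6‑trimethylcyclohex‑2‑ene‑1‑carbaldehyde | O=C[C@H]1C(C)=CCCC1(C)C | intermediate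
13 | (R)‑α‑ionone, (3E)‑4‑[(1R)‑2,6,6‑trimethylcyclohex‑2‑en‑1‑yl]but‑3‑en‑2‑one | CC(=O)/C=C/[C@H]1C(C)=CCCC1(C)C | intermediate
14 | vinyl‑α‑ionol, (1E)‑3‑methyl‑1‑[(1R)‑2,6,6‑trimethylcyclohex‑2‑en‑1‑yl]penta‑1,4‑dien‑3‑ol, both carbinol epimers | C=CC(C)(O)/C=C/[C@H]1C(C)=CCCC1(C)C | intermediate
15 | {(2E,4E)‑3‑methyl‑5‑[(1R)‑2,6,6‑trimethylcyclohex‑2‑en‑1‑yl]penta‑2,4‑dien‑1‑yl}triphenylphosphonium bromide | C(/C=C(C)/C=C/[C@H]1C(C)=CCCC1(C)C)[P+](c1ccccc1)(c1ccccc1)c1ccccc1.[Br-] | intermediate
16 | (2E,6E)‑farnesol | CC(C)=CCC/C(C)=C/CC/C(C)=C/CO | starting material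
17 | (2E,6E)‑farnesyl bromide | CC(C)=CCC/C(C)=C/CC/C(C)=C/CBr | intermediate
18 | [(2E,6E)‑3,7,11‑trimethyldodeca‑2,6,10‑trien‑1‑yl]triphenylphosphonium bromide | CC(C)=CCC/C(C)=C/CC/C(C)=C/C[P+](c1ccccc1)(c1ccccc1)c1ccccc1.[Br-] | intermediate
19 | (2E,4E,6E)‑2,7‑dimethylocta‑2,4,6‑trienedial | O=C/C(C)=C/C=C/C=C(C)/C=O | starting material
20 | [(2E,6E)‑3,7,11‑trimethyldodeca‑2,6,10‑trien‑1‑ylidene]triphenylphosphorane (farnesylidene ylide) | CC(C)=CCC/C(C)=C/CC/C(C)=C/C=P(c1ccccc1)(c1ccccc1)c1ccccc1 | intermediate
21 | (2E,4E,6E,8E,10E,14E)‑2,7,11,15,19‑pentamethylicosa‑2,4,6,8,10,14,18‑heptaenal | CC(C)=CCC/C(C)=C/CC/C(C)=C/C=C/C(C)=C/C=C/C=C(C)/C=O | intermediate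
22 | {(2E,4E)‑3‑methyl‑5‑[(1R)‑2,6,6‑trimethylcyclohex‑2‑en‑1‑yl]penta‑2,4‑dien‑1‑ylidene}triphenylphosphorane (C15 ylide) | c1ccc(cc1)P(=C/C=C(C)/C=C/[C@H]1C(C)=CCCC1(C)C)(c1ccccc1)c1ccccc1 | intermediate
23 | α‑zeacarotene, (6R)‑7',8'‑dihydro‑ε,ψ‑carotene | CC(C)=CCC/C(C)=C/CC/C(C)=C/C=C/C(C)=C/C=C/C=C(C)/C=C/C=C(C)/C=C/[C@H]1C(C)=CCCC1(C)C | target

**Total step count:** 12 (steps 1–8 and 12 on the main line, steps 9–11 on the farnesyl branch).
**Longest linear sequence:** 9 steps (1–8, then 12) from isobutyraldehyde.

**Steps most likely to fail**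

Step 4. After tin–lithium exchange the carbanion may undergo the competing 1,2‑shift, or be protonated to the methyl ether, before it bonds to the ring carbon next to the gem‑dimethyl group. The fallback sets out from 6 and replaces the sigmatropic shift by a directed allylic substitution. Phenyl isocyanate (Et3N, CH2Cl2) gives (1S)‑2,4,4‑trimethylcyclohex‑2‑en‑1‑yl N‑phenylcarbamate F1. Deprotonation with n‑BuLi (THF, −78 °C), addition of CuI and then (isopropoxydimethylsilyl)methylmagnesium chloride (made from (chloromethyl)isopropoxydimethylsilane and Mg) should transfer the silylmethyl group from carbamate‑bound copper to the alkene terminus on the face of the leaving group (syn‑SN2'). This gives isopropoxydimethyl{[(1R)‑2,6,6‑trimethylcyclohex‑2‑en‑1‑yl]methyl}silane F2. Tamao oxidation (H2O2, KF, KHCO3, THF/MeOH) replaces silicon by hydroxyl at the CH2 carbon and comes back to the route at 11.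

Step 6. Enolisation of the hindered aldehyde under the basic olefination may erode the configuration at C6 or move the ring alkene into conjugation, and addition to the crowded formyl group may be slow. The fallback sets out from 12 and avoids any base while the stereocentre is α to a carbonyl. Takai olefination (CHI3, CrCl2, THF, 0 °C) should give (6R)‑6‑[(E)‑2‑iodoethenyl]‑1,5,5‑trimethylcyclohex‑1‑ene F3. Iodine–lithium exchange (t‑BuLi, Et2O, −78 °C) and acylation of the vinyllithium with N‑methoxy‑N‑methylacetamide come back to the route at 13.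

Step 2. Incomplete facial discrimination in the hydride transfer would lower the enantiomeric purity, and no later step can restore it. The fallback sets out from 5 and uses resolution instead of asymmetric reduction. Luche reduction (NaBH4, CeCl3·7H2O, MeOH, 0 °C) gives rac‑2,4,4‑trimethylcyclohex‑2‑en‑1‑ol F4. Acylation with vinyl acetate and lipase from Burkholderia cepacia (MTBE, rt) is expected, by the usual empirical rule for lipases and secondary alcohols, to esterify the R enantiomer to (1R)‑2,4,4‑trimethylcyclohex‑2‑en‑1‑yl acetate F5. The unreacted S alcohol is separated by chromatography and comes back to the route at 6.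

**Further compounds**
F1 | step 4 | (1S)‑2,4,4‑trimethylcyclohex‑2‑en‑1‑yl N‑phenylcarbamate | O=C(Nc1ccccc1)O[C@@H]1C(C)=CC(C)(C)CC1
F2 | step 4 | isopropoxydimethyl{[(1R)‑2,6,6‑trimethylcyclohex‑2‑en‑1‑yl]methyl}silane | CC(C)O[Si](C)(C)C[C@H]1C(C)=CCCC1(C)C
F3 | step 6 | (6R)‑6‑[(E)‑2‑iodoethenyl]‑1,5,5‑trimethylcyclohex‑1‑ene | I/C=C/[C@H]1C(C)=CCCC1(C)C
F4 | step 2 | rac‑2,4,4‑trimethylcyclohex‑2‑en‑1‑ol | OC1C(C)=CC(C)(C)CC1
F5 | step 2 | (1R)‑2,4,4‑trimethylcyclohex‑2‑en‑1‑yl acetate | CC(=O)O[C@H]1C(C)=CC(C)(C)CC1
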